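## Retrosynthetic overview
- Both tertiary carbinols are (S) by CIP analysis of the target SMILES. They come from one double, catalyst-controlled allylation of a bis(2-hydroxyacetophenone). Cross-metathesis and hydrogenation then convert the two allyl groups into 4-methylpentyl chains.
- The diarylmethane comes from a phenol-directed Friedel–Crafts/oxa-Pictet–Spengler coupling of a hydroxymethyl-acetophenone with a formyl-acetophenone. This closes a 1-aryl-phthalan, the only ring formed, which masks "ArCH2Ar′ + CH2OH".
- The benzhydryl C–O bond of the phthalan is cleaved in the last step, together with alkene reduction.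
- Both aryl building blocks come from one commercial bromo-hydroxyacetophenone.

**Assumptions:**
- (S)-3,3′-Br2-BINOL is assumed to give the (S)-carbinols. If the opposite sense is found, use the (R)-catalyst.
- Potassium acetoxymethyltrifluoroborate and allyldiisopropoxyborane are assumed purchasable.

## Route

**Step 1**
Reactants: 1 (4-bromo-2-hydroxyacetophenone); 2 (potassium acetoxymethyltrifluoroborate)
Product: 3 (1-[2-hydroxy-4-(hydroxymethyl)phenyl]ethan-1-one)
Conditions: Pd(OAc)2, XPhos, Cs2CO3, dioxane/H2O, 100 °C; then K2CO3, MeOH, 25 °C (one pot)
Reagents that add atoms: potassium acetoxymethyltrifluoroborate, CC(=O)OC[B-](F)(F)F.[K+] (supplies CH2O; the acetyl is cleaved)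
Why: Suzuki–Miyaura (Molander) coupling replaces Br by CH2OAc, and methanolysis then gives the free benzylic alcohol, leaving the ketone and phenol untouched.

**Step 2**
Reactants: 3 (a portion; the rest goes to step 3)
Product: 4 (4-acetyl-3-hydroxybenzaldehyde)
Conditions: activated MnO2 (15 equiv), CH2Cl2, 40 °C, 12 h
Reagents that add atoms: none
Why: MnO2 oxidises benzylic alcohols selectively and leaves the chelated phenol and the aryl ketone intact.

**Step 3**
Reactants: 3 (1.2 equiv); 4 (1.0 equiv)
Product: 5 (1-(4-acetyl-3-hydroxyphenyl)-6-acetyl-5-hydroxy-1,3-dihydroisobenzofuran; C1 racemic)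
Conditions: TfOH (10 mol%), HFIP, 35 °C, 6 h
Reagents that add atoms: none (H2O is lost)
Why: Acid-catalysed Friedel–Crafts hydroxyalkylation (or the equivalent oxa-Pictet–Spengler closure via the hemiacetal/oxocarbenium) puts the aldehyde carbon at C5 of 3. C5 is para to the phenol OH and is the less hindered site, because C3 is flanked by OH and CH2OH. The ortho CH2OH then traps the benzhydryl cation as the phthalan. The racemic phthalan C1 is destroyed in step 6.

**Step 4**
Reactants: 5; 6 (allyldiisopropoxyborane); 7 ((S)-3,3′-dibromo-BINOL, catalyst)
Product: 8 (bis(homoallylic tertiary alcohol) phthalan, both carbinols (S))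
Conditions: 6 (6 equiv; 2 equiv are consumed by the two phenols), 7 (30 mol%), iPrOH (6 equiv), toluene, 35 °C, 24 h; aqueous NaHCO3 work-up
Reagents that add atoms: allyldiisopropoxyborane, C=CCB(OC(C)C)OC(C)C (two allyl groups)
Why: Proposed new method: the phenols exchange with 6 to give aryloxy(isopropoxy)boron species, a transient in situ protection that costs two equivalents of 6. Meanwhile 7 exchanges with 6 and iPrOH to form a chiral BINOL-allylboronate. It binds each ketone through boron and transfers allyl through a closed chair Zimmerman–Traxler transition state, aryl equatorial, to one carbonyl face. The closest known reaction is the BINOL-catalysed allylboration of aryl methyl ketones with allyldiisopropoxyborane; the new feature is its use on unprotected 2-hydroxyaryl ketones, twice in one pot. Both carbinol stereocentres are set here, and the two C1 epimers of the phthalan converge in step 6.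

**Step 5**
Reactants: 8; 9 (3-methylbut-1-ene)
Product: 10 (bis-(E)-4-methylpent-2-enyl carbinol phthalan, (S,S))
Conditions: Hoveyda–Grubbs II (5 mol%), 1,4-benzoquinone (10 mol%), 9 (20 equiv), CH2Cl2, sealed tube, 40 °C, 16 h
Reagents that add atoms: 3-methylbut-1-ene, C=CC(C)C
Why: Ru-catalysed cross-metathesis of the terminal alkenes with a slowly homodimerising partner gives the CH2CH=CH–CH(CH3)2 chains (E), with ethylene lost. Benzoquinone suppresses alkene isomerisation, and the stereocentres are not involved.

**Step 6**
Reactants: 10
Product: 11 (Disydonol C)
Conditions: H2 (1 atm), 10% Pd/C, EtOAc/EtOH 1:1, 25 °C, 12 h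
Reagents that add atoms: H2, [H][H] (three equivalents: two alkenes and one C–O cleavage)
Why: Hydrogenation saturates both alkenes to 4-methylpentyl chains. The same conditions hydrogenolyse the labile, p-hydroxy-stabilised diarylmethine C–O bond of the phthalan in preference to the primary benzylic C3–O bond. This gives ArCH2Ar′ and the primary CH2OH and removes the racemic C1 centre. Neutral conditions avoid ionising the tertiary benzylic alcohols.

## Verification against the target
- Ring A: the carbinol is para to the bridging CH2 and ortho to OH, and comes from the 4-acetyl-3-hydroxyphenyl unit of 4.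
- Ring B: the bridging CH2 is para to OH. The CH2OH is ortho to the bridge and meta to OH, and the carbinol is ortho to OH. This comes from 3, with bond formation at C5.
- Both carbinols are (S). The CIP priorities are O > Ar > CH2R > CH3 in the allyl, alkenyl and alkyl series, so the spatial arrangement set in step 4 is unchanged through steps 5 and 6.
- The atom balance closes at each step. 3 is C9H10O3, 4 is C9H8O3, and 5 is C18H16O5. Step 4 gives C24H28O5, step 5 gives C30H40O5, and step 6 gives C30H46O5, which matches the target (eight degrees of unsaturation).

## Compound list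
1 | 4-bromo-2-hydroxyacetophenone | CC(=O)c1ccc(Br)cc1O | starting material
2 | potassium acetoxymethyltrifluoroborate | CC(=O)OC[B-](F)(F)F.[K+] | starting material
3 | 1-[2-hydroxy-4-(hydroxymethyl)phenyl]ethanone | CC(=O)c1ccc(CO)cc1O | intermediate
4 | 4-acetyl-3-hydroxybenzaldehyde | CC(=O)c1ccc(C=O)cc1O | intermediate
5 | 1-(4-acetyl-3-hydroxyphenyl)-6-acetyl-5-hydroxyphthalan (C1 racemic) | CC(=O)c1ccc(cc1O)C2OCc3cc(O)c(C(C)=O)cc23 | intermediate
6 | allyldiisopropoxyborane | C=CCB(OC(C)C)OC(C)C | starting material
7 | (S)-3,3′-dibromo-1,1′-bi-2-naphthol (axial configuration S, not encoded in the SMILES) | Oc1c(Br)cc2ccccc2c1-c1c(O)c(Br)cc2ccccc12 | starting material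
8 | bis-allyl (S,S)-tertiary alcohol phthalan | C=CC[C@](C)(O)c1ccc(cc1O)C2OCc3cc(O)c([C@@](C)(O)CC=C)cc23 | intermediate
9 | 3-methylbut-1-ene | C=CC(C)C | starting material
10 | bis-(E)-4-methylpent-2-enyl (S,S) phthalan | CC(C)/C=C/C[C@](C)(O)c1ccc(cc1O)C2OCc3cc(O)c([C@@](C)(O)C/C=C/C(C)C)cc23 | intermediate
11 | Disydonol C | CC(C)CCC[C@](C)(O)c1ccc(Cc2cc([C@@](C)(O)CCCC(C)C)c(O)cc2CO)cc1O | target

## Totals
Total steps: 6. Longest linear sequence: 6 (1 → 3 → 4 → 5 → 8 → 10 → 11).

## Three steps most likely to fail
1. **Step 4, double allylboration of the unprotected substrate (the proposed new step).** The ortho-chelated ketones could be unreactive, or a background reaction through the phenoxy-boron species could lower the ee.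
   - Fallback: silylate both phenols (TBSCl, imidazole) and allylate with the known Ti(OiPr)4/(S)-BINOL/allyltributylstannane system. Remove the TBS groups with TBAF before step 5.
2. **Step 3, regioselective Friedel–Crafts/phthalan closure on the electron-poor acetophenone partners.** Ortho attack, aldehyde self-condensation or over-arylation could compete.
   - Fallback: build the diarylmethane by Negishi coupling instead. Use a benzylzinc from 4-(chloromethyl)-2-OTBS-acetophenone with 5-bromo-2-OTBS-4-(acetoxymethyl)acetophenone (Pd-PEPPSI). Then run the same downstream sequence and remove the protecting groups at the end.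
3. **Step 6, chemoselectivity of the tandem hydrogenation/hydrogenolysis.** The tertiary o-hydroxybenzylic C–OH bonds could also be hydrogenolysed, or the primary benzylic C3–O bond of the phthalan could cleave instead.
   - Fallback: open the phthalan before any tertiary alcohol exists. Treat 5 with Et3SiH/BF3·OEt2 (CH2Cl2, −40 °C), which ionises only the p-hydroxy-stabilised benzhydryl ether, to give the open diarylmethane bearing CH2OH. Carry it through steps 4 and 5, using one extra equivalent of 6 for the free alcohol. Finish with a purely alkene-selective reduction (diimide from TsNHNH2/NaOAc, or Wilkinson's catalyst/H2), which cannot cleave benzylic C–O bonds.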